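Numbering: ring A is C1 (bears the chain), C2 (CH2), C3/C4 (epoxide, methyl on C4), C5 and C6 (ester carbons); the chain is C7 (methylidene carbon) to C11. With the epoxide read back to an alkene, ring A hides a γ,δ-unsaturated carboxylic acid: C7 is the acid carbon, C1 its α-carbon and C3=C4 the γ,δ-bond. Everything rests on disconnecting C1–C2 by [3,3] rearrangement of a lactone silyl ketene acetal, which in one operation closes carbocycle A, places the C3=C4 alkene and sets C1. The precursor is a 6-methyl-6-vinyl δ-lactone carrying the trans C5/C6 diol of diethyl D-tartrate as silyl ethers; the chain is joined later at C7.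

Key step: step 8

Remark: TBS = tert-butyldimethylsilyl; atom labels C1–C11 are those of the first paragraph.

Assumption: in step 14 the (R)-configured oxazoline–sulfonamide ligand is taken as the enantiomer that sends the alkenylchromium reagent to the Re face of aldehyde 21 (giving 8S); if the sense proves opposite, its enantiomer is used with no other change.

Step 1
Reactants: 1 diethyl D-tartrate
Product: 2 diethyl (2S,3S)-2,3-bis(TBSO)butanedioate
Conditions: TBSOTf (2.4 equiv), 2,6-lutidine, CH2Cl2, 0 °C → rt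
Reagents that add atoms: tert-butyldimethylsilyl trifluoromethanesulfonate, CC(C)(C)[Si](C)(C)OS(=O)(=O)C(F)(F)F
Why: Silyl ether formation with a silyl triflate and a hindered pyridine base should silylate both secondary hydroxyls without touching the stereocentres, and bulky, non-chelating, acyclic ethers are what steps 6 and 8 need.

Step 2
Reactants: 2 diethyl (2S,3S)-2,3-bis(TBSO)butanedioate
Product: 3 (2S,3S)-2,3-bis(TBSO)-4-ethoxy-4-oxobutanoic acid
Conditions: KOH (1.0 equiv), EtOH–H2O, 0 °C → rt; aq. HCl to pH 3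
Reagents that add atoms: potassium hydroxide, [K+].[OH-]
Why: Mono-saponification of a C2-symmetric diester gives a single half-ester because the two ester groups are equivalent, and the carboxylate formed first repels hydroxide so that one equivalent of base should stop largely at this stage (recovered 2 is recycled).

Step 3
Reactants: 3 (2S,3S)-2,3-bis(TBSO)-4-ethoxy-4-oxobutanoic acid
Product: 5 ethyl (2S,3S)-2,3-bis(TBSO)-5-diazo-4-oxopentanoate, via acid chloride 4 (not isolated)
Conditions: Me2C=C(Cl)NMe2 (1.2 equiv), CH2Cl2, 0 °C → rt; then CH2N2 (3 equiv), Et2O, 0 °C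
Reagents that add atoms: diazomethane, C=[N+]=[N-] (1-chloro-N,N,2-trimethylprop-1-en-1-amine, CC(C)=C(Cl)N(C)C, supplies only the chlorine of intermediate 4)
Why: First stage of an Arndt–Eistert homologation, in which the neutral α-chloroenamine makes the acid chloride without free HCl and acylation of diazomethane gives the α-diazoketone, with no bond to a stereocentre broken.

Step 4
Reactants: 5 ethyl (2S,3S)-2,3-bis(TBSO)-5-diazo-4-oxopentanoate
Product: 6 (3R,4S)-3,4-bis(TBSO)-5-ethoxy-5-oxopentanoic acid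
Conditions: PhCO2Ag (0.1 equiv), Et3N, THF–H2O, rt, dark
Reagents that add atoms: water, O
Why: In the silver-catalysed Wolff rearrangement C6 migrates with retention to the carbene carbon and water traps the ketene, so a CH2 group (C1) is inserted between C6 and the carboxyl carbon (C7) under conditions that never form an ester enolate.

Step 5
Reactants: 6 (3R,4S)-3,4-bis(TBSO)-5-ethoxy-5-oxopentanoic acid
Product: 8 (3R,4S)-3,4-bis(TBSO)-5-oxohexanoic acid, via Weinreb amide acid 7 (not isolated)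
Conditions: MeNHOMe·HCl (2.5 equiv), iPrMgCl (6 equiv), THF, −20 °C; then MeMgBr (3 equiv), −20 → 0 °C; aq. citric acid
Reagents that add atoms: methylmagnesium bromide, C[Mg]Br (N,O-dimethylhydroxylamine hydrochloride, CNOC.Cl, supplies only the amide group of intermediate 7)
Why: Weinreb ketone synthesis run in one flask, where the chloromagnesium amide converts the α-silyloxy ethyl ester to the N-methoxy-N-methylamide while the acid is masked as its magnesium carboxylate, and the chelated adduct with MeMgBr cannot add a second time.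

Step 6
Reactants: 8 (3R,4S)-3,4-bis(TBSO)-5-oxohexanoic acid, 9 vinylmagnesium bromide (3.5 equiv)
Product: 10 (3R,4S,5R)-3,4-bis(TBSO)-5-hydroxy-5-methylhept-6-enoic acid
Conditions: THF, −78 → −40 °C; aq. citric acid
Reagents that add atoms: none
Why: Grignard 1,2-addition under polar Felkin–Anh control, in which the non-chelating C5 silyl ether stands anti to the incoming vinyl group and so sets the C4 carbinol centre (5R in 10, vinyl later cis to the C6 oxygen in the lactone), while the carboxylate is inert to the reagent.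

Step 7
Reactants: 10 (3R,4S,5R)-3,4-bis(TBSO)-5-hydroxy-5-methylhept-6-enoic acid
Product: 11 (4R,5S,6R)-4,5-bis(TBSO)-6-ethenyl-6-methyloxan-2-one
Conditions: EDCI·HCl (1.5 equiv), DMAP (0.2 equiv), CH2Cl2, 0 °C → rt
Reagents that add atoms: none
Why: Carbodiimide (Steglich-type) lactonisation closes the six-membered ring from the tertiary hydroxyl under near-neutral conditions that spare the tertiary allylic C–O bond and involve no stereocentre.

Step 8
Reactants: 11 (4R,5S,6R)-4,5-bis(TBSO)-6-ethenyl-6-methyloxan-2-one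
Product: 14 (1S,5R,6R)-5,6-bis(TBSO)-4-methylcyclohex-3-ene-1-carboxylic acid, via silyl ketene acetal 12 (not isolated), via trimethylsilyl ester 13 (not isolated)
Conditions: Me3SiCl/Et3N (premixed, 4 equiv), THF, −78 °C, then LiN(iPr)2 (1.5 equiv); −78 °C → rt; PhMe, 100 °C; aq. citric acid, THF, rt
Reagents that add atoms: chlorotrimethylsilane, C[Si](C)(C)Cl (silyl group of intermediates 12 and 13 only; 14 gains nothing but hydrogen)
Why: LiN(iPr)2 deprotonates C1 of 11 with Me3SiCl already present, so the enolate is O-silylated at −78 °C before the C6 silyloxy group can be expelled, and ketene acetal 12 then undergoes a concerted suprafacial [3,3] shift on heating in which C1–C2 forms as the ring C4–O bond breaks, giving silyl ester 13 and, after hydrolysis, acid 14. The closest known reaction type is the Ireland–Claisen rearrangement of vinyl-substituted lactone silyl ketene acetals to cycloalkene carboxylic acids. Ring A closes as a six-membered carbocycle through the boat-like, bicyclo[2.2.2]octadiene-type transition state that the tether enforces, the former vinyl π bond ending endocyclic and necessarily cis as C3=C4 with the methyl on C4. The only new stereocentre, C1, is controlled by the C4 carbinol centre of 11, which is consumed: the vinyl group is cis to the C6 oxygen, C2 can reach C1 only on that face, and the carboxyl therefore ends trans to C6–O (1S) without any epimerisation. The step needs silylation and rearrangement to outrun β-elimination and intermolecular condensation, which the internal quench, the neutral character of 12 and the acyclic silyl ethers (they let the C5–C6 bond eclipse in the boat) should secure.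

Step 9
Reactants: 14 (1S,5R,6R)-5,6-bis(TBSO)-4-methylcyclohex-3-ene-1-carboxylic acid
Product: 15 (1S,5R,6R)-5,6-bis(TBSO)-N-methoxy-N,4-dimethylcyclohex-3-ene-1-carboxamide
Conditions: MeNHOMe·HCl, EDCI·HCl, HOBt, N-methylmorpholine, CH2Cl2, 0 °C → rt
Reagents that add atoms: N,O-dimethylhydroxylamine hydrochloride, CNOC.Cl
Why: Carbodiimide/HOBt amidation to the Weinreb amide runs through the active ester under weakly basic conditions, so C1 (α to the carbonyl, β to a silyloxy group) should neither epimerise nor eliminate.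

Step 10
Reactants: 15 (1S,5R,6R)-5,6-bis(TBSO)-N-methoxy-N,4-dimethylcyclohex-3-ene-1-carboxamide
Product: 16 1-[(1S,5R,6R)-5,6-bis(TBSO)-4-methylcyclohex-3-en-1-yl]ethan-1-one
Conditions: MeMgBr (2 equiv), THF, −20 → 0 °C; aq. NH4Cl
Reagents that add atoms: methylmagnesium bromide, C[Mg]Br
Why: In the Weinreb ketone synthesis the magnesium chelate stops addition at the ketone stage and liberates the ketone only in the cold quench, which preserves C1.

Step 11
Reactants: 16 1-[(1S,5R,6R)-5,6-bis(TBSO)-4-methylcyclohex-3-en-1-yl]ethan-1-one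
Product: 18 1-[(1S,5R,6R)-5,6-bis(TBSO)-4-methylcyclohex-3-en-1-yl]ethenyl trifluoromethanesulfonate, via potassium enolate 17 (not isolated)
Conditions: KN(SiMe3)2 (1.2 equiv), THF, −78 °C (ketone added to base); then PhNTf2, −78 → −20 °C
Reagents that add atoms: N-phenylbis(trifluoromethanesulfonimide), FC(F)(F)S(=O)(=O)N(c1ccccc1)S(=O)(=O)C(F)(F)F (potassium bis(trimethylsilyl)amide, C[Si](C)(C)[N-][Si](C)(C)C.[K+], supplies only the potassium of intermediate 17)
Why: Kinetic deprotonation of the methyl group (the hindered C1 methine is left alone, so no enolate that could expel the C6 silyloxy group arises) followed by O-triflation should give the 1,1-disubstituted alkenyl triflate.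

Step 12
Reactants: 19 4-methylpent-3-en-1-ol
Product: 20 2-[(2R)-3,3-dimethyloxiran-2-yl]ethan-1-ol
Conditions: 1,2:4,5-di-O-isopropylidene-β-D-erythro-hexo-2,3-diulo-2,6-pyranose (0.3 equiv), KHSO5 (as Oxone), K2CO3, Bu4NHSO4 (cat.), MeCN–(MeO)2CH2–aq. Na2B4O7 buffer, 0 °C
Reagents that add atoms: potassium peroxymonosulfate, [K+].[O-]S(=O)(=O)OO
Why: In the Shi asymmetric epoxidation the dioxirane of the D-fructose-derived ketone transfers oxygen to the trisubstituted alkene through a spiro transition state that should set C10 as R, and the basic buffer keeps the 3,4-epoxy alcohol from cyclising.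

Step 13
Reactants: 20 2-[(2R)-3,3-dimethyloxiran-2-yl]ethan-1-ol
Product: 21 [(2R)-3,3-dimethyloxiran-2-yl]acetaldehyde
Conditions: Dess–Martin periodinane, NaHCO3, CH2Cl2, 0 °C; used at once
Reagents that add atoms: none
Why: Buffered Dess–Martin oxidation should give the β,γ-epoxy aldehyde without acid-induced epoxide opening or enolisation, and C10 is not α to the carbonyl.

Step 14
Reactants: 18 1-[(1S,5R,6R)-5,6-bis(TBSO)-4-methylcyclohex-3-en-1-yl]ethenyl trifluoromethanesulfonate, 21 [(2R)-3,3-dimethyloxiran-2-yl]acetaldehyde (1.5 equiv)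
Product: 22 (2S)-3-[(1R,5R,6R)-5,6-bis(TBSO)-4-methylcyclohex-3-en-1-yl]-1-[(2R)-3,3-dimethyloxiran-2-yl]but-3-en-2-ol
Conditions: CrCl2 (4 equiv), (R)-N-[2-(4-isopropyl-4,5-dihydro-1,3-oxazol-2-yl)-6-methylphenyl]methanesulfonamide (4.4 equiv), Et3N (4.4 equiv), THF, rt; then NiCl2 (0.1 equiv), 18, 21, rt
Reagents that add atoms: none
Why: In the Nozaki–Hiyama–Kishi coupling zerovalent nickel inserts into the C–OTf bond and transmetalation gives an alkenyl species of trivalent chromium that adds only to the aldehyde to form C7–C8, with the chiral sulfonamide–oxazoline ligand on chromium (asymmetric variant) selecting the Re face of 21 to set C8 as S under neutral conditions that should spare silyl ethers and epoxide.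

Step 15
Reactants: 22 (2S)-3-[(1R,5R,6R)-5,6-bis(TBSO)-4-methylcyclohex-3-en-1-yl]-1-[(2R)-3,3-dimethyloxiran-2-yl]but-3-en-2-ol
Product: 23 (1R,2R,6R)-6-[(3S)-4-[(2R)-3,3-dimethyloxiran-2-yl]-3-hydroxybut-1-en-2-yl]-3-methylcyclohex-3-ene-1,2-diol
Conditions: Bu4NF (3 equiv), THF, 0 °C → rt; aq. NH4Cl
Reagents that add atoms: none
Why: Fluoride desilylation frees the C5 and C6 hydroxyls under basic conditions in which the trisubstituted epoxide and the alkenes are stable and 5-endo attack of the C8 alkoxide on the epoxide is disfavoured.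

Step 16
Reactants: 23 (1R,2R,6R)-6-[(3S)-4-[(2R)-3,3-dimethyloxiran-2-yl]-3-hydroxybut-1-en-2-yl]-3-methylcyclohex-3-ene-1,2-diol, 24 angelic acid (9 equiv)
Product: 26 (1R,2R,6R)-6-[(3S)-4-[(2R)-3,3-dimethyloxiran-2-yl]-3-{[(2Z)-2-methylbut-2-enoyl]oxy}but-1-en-2-yl]-3-methylcyclohex-3-ene-1,2-diyl bis[(2Z)-2-methylbut-2-enoate], via mixed anhydride 25 (not isolated)
Conditions: 2,4,6-Cl3C6H2COCl (9 equiv), Et3N, PhMe, rt, filtered; then 23, 80 °C
Reagents that add atoms: 2,4,6-trichlorobenzoyl chloride, O=C(Cl)c1c(Cl)cc(Cl)cc1Cl (aroyl group of intermediate 25 only)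
Why: Yamaguchi-type esterification through the preformed mixed anhydride should acylate all three secondary hydroxyls on heating without a nucleophilic catalyst, which is the regime that keeps the Z geometry of angelates.

Step 17
Reactants: 26 tris-angelate (name as in step 16)
Product: 27 CNP0258231.1 (target)
Conditions: mCPBA (1.1 equiv), NaHCO3, CH2Cl2, 0 °C
Reagents that add atoms: 3-chloroperbenzoic acid, OOC(=O)c1cccc(Cl)c1
Why: Prilezhaev epoxidation should take the only electron-rich trisubstituted alkene (the 1,1-disubstituted alkene next to an ester and the conjugated angelates are deactivated) from the face anti to the allylic C5 angelate and the C1 chain, which sets C3 and C4.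

Compound list
1 | diethyl D-tartrate, diethyl (2S,3S)-2,3-dihydroxybutanedioate | CCOC(=O)[C@@H](O)[C@H](O)C(=O)OCC | starting material
2 | diethyl (2S,3S)-2,3-bis(TBSO)butanedioate | CCOC(=O)[C@@H](O[Si](C)(C)C(C)(C)C)[C@H](O[Si](C)(C)C(C)(C)C)C(=O)OCC | intermediate
3 | (2S,3S)-2,3-bis(TBSO)-4-ethoxy-4-oxobutanoic acid | CCOC(=O)[C@@H](O[Si](C)(C)C(C)(C)C)[C@H](O[Si](C)(C)C(C)(C)C)C(=O)O | intermediate
4 | ethyl (2S,3S)-2,3-bis(TBSO)-4-chloro-4-oxobutanoate | CCOC(=O)[C@@H](O[Si](C)(C)C(C)(C)C)[C@H](O[Si](C)(C)C(C)(C)C)C(=O)Cl | intermediate (not isolated)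
5 | ethyl (2S,3S)-2,3-bis(TBSO)-5-diazo-4-oxopentanoate | CCOC(=O)[C@@H](O[Si](C)(C)C(C)(C)C)[C@H](O[Si](C)(C)C(C)(C)C)C(=O)C=[N+]=[N-] | intermediate
6 | (3R,4S)-3,4-bis(TBSO)-5-ethoxy-5-oxopentanoic acid | CCOC(=O)[C@@H](O[Si](C)(C)C(C)(C)C)[C@H](O[Si](C)(C)C(C)(C)C)CC(=O)O | intermediate
7 | (3R,4S)-3,4-bis(TBSO)-5-[methoxy(methyl)amino]-5-oxopentanoic acid | CON(C)C(=O)[C@@H](O[Si](C)(C)C(C)(C)C)[C@H](O[Si](C)(C)C(C)(C)C)CC(=O)O | intermediate (not isolated)
8 | (3R,4S)-3,4-bis(TBSO)-5-oxohexanoic acid | CC(=O)[C@@H](O[Si](C)(C)C(C)(C)C)[C@H](O[Si](C)(C)C(C)(C)C)CC(=O)O | intermediate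
9 | vinylmagnesium bromide | C=C[Mg]Br | starting material
10 | (3R,4S,5R)-3,4-bis(TBSO)-5-hydroxy-5-methylhept-6-enoic acid | C=C[C@@](C)(O)[C@@H](O[Si](C)(C)C(C)(C)C)[C@H](O[Si](C)(C)C(C)(C)C)CC(=O)O | intermediate
11 | (4R,5S,6R)-4,5-bis(TBSO)-6-ethenyl-6-methyloxan-2-one | O=C1C[C@@H](O[Si](C)(C)C(C)(C)C)[C@H](O[Si](C)(C)C(C)(C)C)[C@@](C)(C=C)O1 | intermediate (key-step precursor)
12 | (2R,3S,4R)-3,4-bis(TBSO)-2-ethenyl-2-methyl-6-(trimethylsilyloxy)-3,4-dihydro-2H-pyran | C[Si](C)(C)OC1=C[C@@H](O[Si](C)(C)C(C)(C)C)[C@H](O[Si](C)(C)C(C)(C)C)[C@@](C)(C=C)O1 | intermediate (not isolated)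
13 | trimethylsilyl (1S,5R,6R)-5,6-bis(TBSO)-4-methylcyclohex-3-ene-1-carboxylate | C[Si](C)(C)OC(=O)[C@H]1CC=C(C)[C@@H](O[Si](C)(C)C(C)(C)C)[C@@H]1O[Si](C)(C)C(C)(C)C | intermediate (not isolated)
14 | (1S,5R,6R)-5,6-bis(TBSO)-4-methylcyclohex-3-ene-1-carboxylic acid | OC(=O)[C@H]1CC=C(C)[C@@H](O[Si](C)(C)C(C)(C)C)[C@@H]1O[Si](C)(C)C(C)(C)C | intermediate (key-step product)
15 | (1S,5R,6R)-5,6-bis(TBSO)-N-methoxy-N,4-dimethylcyclohex-3-ene-1-carboxamide | CON(C)C(=O)[C@H]1CC=C(C)[C@@H](O[Si](C)(C)C(C)(C)C)[C@@H]1O[Si](C)(C)C(C)(C)C | intermediate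
16 | 1-[(1S,5R,6R)-5,6-bis(TBSO)-4-methylcyclohex-3-en-1-yl]ethan-1-one | CC(=O)[C@H]1CC=C(C)[C@@H](O[Si](C)(C)C(C)(C)C)[C@@H]1O[Si](C)(C)C(C)(C)C | intermediate
17 | potassium 1-[(1S,5R,6R)-5,6-bis(TBSO)-4-methylcyclohex-3-en-1-yl]ethen-1-olate | [K+].[O-]C(=C)[C@H]1CC=C(C)[C@@H](O[Si](C)(C)C(C)(C)C)[C@@H]1O[Si](C)(C)C(C)(C)C | intermediate (not isolated)
18 | 1-[(1S,5R,6R)-5,6-bis(TBSO)-4-methylcyclohex-3-en-1-yl]ethenyl trifluoromethanesulfonate | C=C(OS(=O)(=O)C(F)(F)F)[C@H]1CC=C(C)[C@@H](O[Si](C)(C)C(C)(C)C)[C@@H]1O[Si](C)(C)C(C)(C)C | intermediate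
19 | 4-methylpent-3-en-1-ol | CC(C)=CCCO | starting material
20 | 2-[(2R)-3,3-dimethyloxiran-2-yl]ethan-1-ol | OCC[C@H]1OC1(C)C | intermediate
21 | [(2R)-3,3-dimethyloxiran-2-yl]acetaldehyde | O=CC[C@H]1OC1(C)C | intermediate
22 | (2S)-3-[(1R,5R,6R)-5,6-bis(TBSO)-4-methylcyclohex-3-en-1-yl]-1-[(2R)-3,3-dimethyloxiran-2-yl]but-3-en-2-ol | C=C([C@H](C[C@H]1OC1(C)C)O)[C@H]1CC=C(C)[C@@H](O[Si](C)(C)C(C)(C)C)[C@@H]1O[Si](C)(C)C(C)(C)C | intermediate
23 | (1R,2R,6R)-6-[(3S)-4-[(2R)-3,3-dimethyloxiran-2-yl]-3-hydroxybut-1-en-2-yl]-3-methylcyclohex-3-ene-1,2-diol | C=C([C@H](C[C@H]1OC1(C)C)O)[C@H]1CC=C(C)[C@@H](O)[C@@H]1O | intermediate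
24 | angelic acid, (2Z)-2-methylbut-2-enoic acid | C/C=C(/C)C(=O)O | starting material
25 | (2Z)-2-methylbut-2-enoic 2,4,6-trichlorobenzoic anhydride | C/C=C(/C)C(=O)OC(=O)c1c(Cl)cc(Cl)cc1Cl | intermediate (not isolated)
26 | (1R,2R,6R)-6-[(3S)-4-[(2R)-3,3-dimethyloxiran-2-yl]-3-{[(2Z)-2-methylbut-2-enoyl]oxy}but-1-en-2-yl]-3-methylcyclohex-3-ene-1,2-diyl bis[(2Z)-2-methylbut-2-enoate] | C=C([C@H](C[C@H]1OC1(C)C)OC(=O)/C(C)=C\C)[C@H]1CC=C(C)[C@@H](OC(=O)/C(C)=C\C)[C@@H]1OC(=O)/C(C)=C\C | intermediate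
27 | CNP0258231.1 (3,4-epoxide of 26, oxygen anti to the C5 ester) | C=C([C@H](C[C@H]1OC1(C)C)OC(=O)/C(C)=C\C)[C@H]1C[C@@H]2O[C@]2(C)[C@@H](OC(=O)/C(C)=C\C)[C@@H]1OC(=O)/C(C)=C\C | target

Total step count: 17. Longest linear sequence: 15 (steps 1–11 and 14–17, from diethyl D-tartrate); steps 12–13 form the side-chain branch.

Steps most likely to fail

Step 8. The enolate may lose the C6 silyloxy group by β-elimination before it is silylated. The fallback makes that oxygen unable to leave instead of racing it. From lactone 11 the less hindered C6 silyl ether is removed (HF·pyridine, pyridine, THF, 0 °C) to give (4R,5S,6R)-5-(TBSO)-6-ethenyl-4-hydroxy-6-methyloxan-2-one F1. Two equivalents of LiN(iPr)2 at −78 °C form the alkoxide–enolate dianion (Fráter–Seebach-type; an oxide is not expelled), and Me3SiCl then caps both oxygens to give (2R,3S,4R)-3-(TBSO)-2-ethenyl-2-methyl-4,6-bis(trimethylsilyloxy)-3,4-dihydro-2H-pyran F2. Heating in toluene should rearrange it, as in the dianionic ester-enolate Claisen rearrangements of β-hydroxy allyl esters, to trimethylsilyl (1S,5R,6R)-5-(TBSO)-4-methyl-6-(trimethylsilyloxy)cyclohex-3-ene-1-carboxylate F3. Aqueous acid gives (1S,5R,6R)-5-(TBSO)-6-hydroxy-4-methylcyclohex-3-ene-1-carboxylic acid F4. TBSOTf/2,6-lutidine gives tert-butyldimethylsilyl (1S,5R,6R)-5,6-bis(TBSO)-4-methylcyclohex-3-ene-1-carboxylate F5, and K2CO3 in aqueous MeOH cleaves the silyl ester to rejoin the route at 14.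

Step 14. Ligand control may give poor facial selectivity at the aldehyde. The fallback sets C8 by reduction instead of by addition. Triflate 18 and aldehyde 21 are coupled without ligand (CrCl2, cat. NiCl2, DMF, rt) to 3-[(1R,5R,6R)-5,6-bis(TBSO)-4-methylcyclohex-3-en-1-yl]-1-[(2R)-3,3-dimethyloxiran-2-yl]but-3-en-2-ol as a mixture of C8 epimers F6. Buffered Dess–Martin oxidation at 0 °C gives 3-[(1R,5R,6R)-5,6-bis(TBSO)-4-methylcyclohex-3-en-1-yl]-1-[(2R)-3,3-dimethyloxiran-2-yl]but-3-en-2-one F7. Corey–Bakshi–Shibata reduction with (R)-2-methyl-CBS-oxazaborolidine and catecholborane in toluene at −78 °C (alkenyl as the large group, hydride to the Re face) should return the route to 22.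

Step 17. The peracid may show poor facial selectivity on the ring alkene or attack the other alkenes. The fallback replaces substrate control by reagent control: 26 is epoxidised under Shi conditions with the L-fructose-derived enantiomer of the ketone of step 12 (KHSO5, K2CO3, buffered MeCN–(MeO)2CH2–H2O, 0 °C). Its spiro transition state should deliver oxygen to the face of C3=C4 anti to the C5 ester, and it is selective for electron-rich trisubstituted alkenes. This leads directly from 26 to 27 without a new intermediate.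

Further compounds
F1 | step 8 | (4R,5S,6R)-5-(TBSO)-6-ethenyl-4-hydroxy-6-methyloxan-2-one | O=C1C[C@@H](O)[C@H](O[Si](C)(C)C(C)(C)C)[C@@](C)(C=C)O1
F2 | step 8 | (2R,3S,4R)-3-(TBSO)-2-ethenyl-2-methyl-4,6-bis(trimethylsilyloxy)-3,4-dihydro-2H-pyran | C[Si](C)(C)OC1=C[C@@H](O[Si](C)(C)C)[C@H](O[Si](C)(C)C(C)(C)C)[C@@](C)(C=C)O1
F3 | step 8 | trimethylsilyl (1S,5R,6R)-5-(TBSO)-4-methyl-6-(trimethylsilyloxy)cyclohex-3-ene-1-carboxylate | C[Si](C)(C)OC(=O)[C@H]1CC=C(C)[C@@H](O[Si](C)(C)C(C)(C)C)[C@@H]1O[Si](C)(C)C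
F4 | step 8 | (1S,5R,6R)-5-(TBSO)-6-hydroxy-4-methylcyclohex-3-ene-1-carboxylic acid | OC(=O)[C@H]1CC=C(C)[C@@H](O[Si](C)(C)C(C)(C)C)[C@@H]1O
F5 | step 8 | tert-butyldimethylsilyl (1S,5R,6R)-5,6-bis(TBSO)-4-methylcyclohex-3-ene-1-carboxylate | CC(C)(C)[Si](C)(C)OC(=O)[C@H]1CC=C(C)[C@@H](O[Si](C)(C)C(C)(C)C)[C@@H]1O[Si](C)(C)C(C)(C)C
F6 | step 14 | 3-[(1R,5R,6R)-5,6-bis(TBSO)-4-methylcyclohex-3-en-1-yl]-1-[(2R)-3,3-dimethyloxiran-2-yl]but-3-en-2-ol, mixture of C8 epimers | C=C(C(O)C[C@H]1OC1(C)C)[C@H]1CC=C(C)[C@@H](O[Si](C)(C)C(C)(C)C)[C@@H]1O[Si](C)(C)C(C)(C)C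
F7 | step 14 | 3-[(1R,5R,6R)-5,6-bis(TBSO)-4-methylcyclohex-3-en-1-yl]-1-[(2R)-3,3-dimethyloxiran-2-yl]but-3-en-2-one | C=C(C(=O)C[C@H]1OC1(C)C)[C@H]1CC=C(C)[C@@H](O[Si](C)(C)C(C)(C)C)[C@@H]1O[Si](C)(C)C(C)(C)C
F0 | step 17 | none | none
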